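Numbering the ring C1 (CH–iPr), C2=C3, C4 (C(Me)OH), C5–C7, C8/C9 (epoxide) and C10 (CH–O ester), the route rests on the 1,5-relationship between the C4 carbinol carbon and the C8–C9 epoxide: as ketone and Z-alkene they form the retron of an anionic oxy-Cope rearrangement. One operation expands a cyclohexane (C1, C2, C3, C4, C9, C10) into the cyclodecane by forming C6–C7 while C4–C9 breaks, and fixes the Z-C8=C9 geometry. The precursor is a cyclohexanol with an axial vinyl group on C4, a cis equatorial isopropenyl group on C9 and an axial phenylselanyl group on C3, which later delivers the E-C2=C3 alkene.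

Key step: step 8

Remark: ring positions of the ten-membered compounds follow the numbering above (not IUPAC); in it the target is 1S,2E,4R,8S,9R,10R, with the three oxygens at C4, C8/C9 and C10 on one ring face (α) and isopropyl and both methyls on the other (β), and C7 and C10 cis on the epoxide.

Step 1
Reactants: 1 3-methylbutanal; 2 but-3-en-2-one
Product: 4 (R)-4-isopropylcyclohex-2-en-1-one, via (R)-2-isopropyl-5-oxohexanal 3 (not isolated)
Conditions: (R)-2-[methoxy(diphenyl)methyl]pyrrolidine (5 mol%), ethyl 3,4-dihydroxybenzoate (20 mol%), neat, 4 °C; then LiOH (10 mol%), i-PrOH, rt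
Reagents that add atoms: but-3-en-2-one 2, CC(=O)C=C
Why: Enamine-catalysed Michael addition, in which the diarylprolinol ether shields one face of the E-enamine and so should set the isopropyl-bearing centre as R, followed by intramolecular aldol condensation (Robinson-type annulation) that leaves this γ-centre untouched.

Step 2
Reactants: 4 (R)-4-isopropylcyclohex-2-en-1-one
Product: 5 (R)-2-iodo-4-isopropylcyclohex-2-en-1-one
Conditions: I2, pyridine, CH2Cl2, 0 °C to rt
Reagents that add atoms: iodine, I-I
Why: α-Iodination of the enone by conjugate addition of pyridine, iodination of the enolate and elimination, which does not involve the C4 centre.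

Step 3
Reactants: 5 (R)-2-iodo-4-isopropylcyclohex-2-en-1-one; 6 isopropenylboronic acid pinacol ester
Product: 7 (R)-4-isopropyl-2-(prop-1-en-2-yl)cyclohex-2-en-1-one
Conditions: PdCl2(dppf) (5 mol%), K3PO4, THF/H2O, 40 °C; product used at once (prone to Diels–Alder dimerisation)
Reagents that add atoms: isopropenylboronic acid pinacol ester 6, CC(=C)B1OC(C)(C)C(C)(C)O1
Why: Suzuki–Miyaura coupling of an electron-poor alkenyl iodide with an alkenylboronate, a standard route to 2-alkenyl enones.

Step 4
Reactants: 7 (R)-4-isopropyl-2-(prop-1-en-2-yl)cyclohex-2-en-1-one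
Product: 9 (2S,3R,4R)-3-hydroxy-4-isopropyl-2-(prop-1-en-2-yl)cyclohexan-1-one, via all-trans 3-boryl ketone 8 (not isolated)
Conditions: CuCl (5 mol%), DPEphos (5 mol%), NaOtBu (10 mol%), B2pin2, MeOH (2 equiv), THF, rt; then NaBO3·4H2O, THF/H2O, rt
Reagents that add atoms: sodium perborate, [Na+].[O-]OB=O (oxygen at C3; B2pin2 adds boron only to intermediate 8)
Why: Copper-catalysed conjugate borylation should put boron on C3 anti to the C4 isopropyl group, the enolisable C2 centre settles under the alkoxide into the all-equatorial 2,3-trans arrangement (α-protonation of the dienolate being faster than γ-protonation, the alkene stays out of conjugation), and perborate oxidation replaces boron by hydroxyl with retention.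

Step 5
Reactants: 9 (2S,3R,4R)-3-hydroxy-4-isopropyl-2-(prop-1-en-2-yl)cyclohexan-1-one
Product: 10 (2S,3R,4R)-3-[(tert-butyldimethylsilyl)oxy]-4-isopropyl-2-(prop-1-en-2-yl)cyclohexan-1-one
Conditions: TBSOTf, 2,6-lutidine, CH2Cl2, −78 °C
Reagents that add atoms: tert-butyldimethylsilyl triflate, CC(C)(C)[Si](C)(C)OS(=O)(=O)C(F)(F)F
Why: Silyl triflate silylation of a hindered secondary alcohol, which blocks retro-aldol and alkoxide chemistry in the basic steps that follow.

Step 6
Reactants: 10 (2S,3R,4R)-3-[(tert-butyldimethylsilyl)oxy]-4-isopropyl-2-(prop-1-en-2-yl)cyclohexan-1-one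
Product: 11 (2S,3R,4R,6S)-3-[(tert-butyldimethylsilyl)oxy]-4-isopropyl-6-(phenylselanyl)-2-(prop-1-en-2-yl)cyclohexan-1-one
Conditions: LiN(iPr)2, THF, −78 °C; then PhSeCl, −78 °C
Reagents that add atoms: benzeneselenenyl chloride, Cl[Se]c1ccccc1
Why: Kinetic deprotonation at the unhindered C6 methylene followed by electrophilic α-selenenylation of the lithium enolate, where axial attack on the chair with three equatorial substituents should give the axial (6S) selenide, trans to the C2 isopropenyl group.

Step 7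
Reactants: 11 (2S,3R,4R,6S)-3-[(tert-butyldimethylsilyl)oxy]-4-isopropyl-6-(phenylselanyl)-2-(prop-1-en-2-yl)cyclohexan-1-one; 12 vinylmagnesium bromide
Product: 13 (1R,2S,3R,4R,6S)-3-[(tert-butyldimethylsilyl)oxy]-1-ethenyl-4-isopropyl-6-(phenylselanyl)-2-(prop-1-en-2-yl)cyclohexan-1-ol
Conditions: CeCl3, THF, −78 °C
Reagents that add atoms: vinylmagnesium bromide 12, C=C[Mg]Br
Why: Organocerium 1,2-addition (which suppresses enolisation of the α-seleno ketone) under Felkin–Anh control, where attack anti to the axial C6–Se bond is axial attack, so the vinyl group should enter cis to the equatorial isopropenyl group and leave an equatorial hydroxyl (1R).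

Step 8
Reactants: 13 (1R,2S,3R,4R,6S)-3-[(tert-butyldimethylsilyl)oxy]-1-ethenyl-4-isopropyl-6-(phenylselanyl)-2-(prop-1-en-2-yl)cyclohexan-1-ol
Product: 16 (1R,3S,8Z,10R)-10-[(tert-butyldimethylsilyl)oxy]-1-isopropyl-8-methyl-3-(phenylselanyl)cyclodec-8-en-4-one, via potassium alkoxide 14 (not isolated), via potassium enolate 15 (not isolated)
Conditions: KH, 18-crown-6, THF, 0 to 40 °C; then sat. aq. NH4Cl, −78 °C
Reagents that add atoms: none
Why: The potassium alkoxide 14 is a 3-oxido-1,5-diene (C6=C5–C4(O–)–C9–C8=C7) and should undergo a concerted alkoxide-accelerated [3,3]-sigmatropic shift in which the C6–C7 bond forms as the C4–C9 bond breaks, giving enolate 15, which is protonated at C5 on work-up. The closest known reaction type is the anionic oxy-Cope ring expansion of 1,2-dialkenylcyclohexanols to cyclodec-5-enones. The ten-membered ring is closed by a four-atom ring expansion of the cyclohexane through a chair-like six-centre transition state fused to the cyclohexane chair, not by an end-to-end cyclisation. No new stereocentre is formed (C1, C3 and C10 are carried over, C4 and C9 become trigonal), and the one new stereo-element, the C8=C9 geometry, is fixed as Z by the substrate chair that keeps isopropyl, silyloxy and isopropenyl equatorial and the vinyl group axial, because the C9–C10 ring bond is then axial in the pericyclic chair. The step needs the [3,3] shift to outrun [1,3] shift and C–C fragmentation and needs the C3 selenide to survive with its configuration: the gauche axial-vinyl/equatorial-isopropenyl pair is pre-organised for the chair, the oxido group is gauche (not antiperiplanar) to the C–Se bond, and a hydride base with a cold quench leaves no proton shuttle that could move the kinetic C4=C5 enolate towards C3.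

Step 9
Reactants: 16 (1R,3S,8Z,10R)-10-[(tert-butyldimethylsilyl)oxy]-1-isopropyl-8-methyl-3-(phenylselanyl)cyclodec-8-en-4-one; 17 methylmagnesium bromide
Product: 18 (1R,3S,4R,8Z,10R)-10-[(tert-butyldimethylsilyl)oxy]-1-isopropyl-4,8-dimethyl-3-(phenylselanyl)cyclodec-8-en-4-ol
Conditions: CeCl3, THF, −78 °C
Reagents that add atoms: methylmagnesium bromide 17, C[Mg]Br
Why: 1,2-Addition to an α-seleno ketone (β-hydroxy selenide synthesis), expected to follow the Felkin–Anh model with the C3–Se bond on the α face antiperiplanar to the incoming methyl, so that methyl enters on the β (isopropyl) face and C4 becomes R.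

Step 10
Reactants: 18 (1R,3S,4R,8Z,10R)-10-[(tert-butyldimethylsilyl)oxy]-1-isopropyl-4,8-dimethyl-3-(phenylselanyl)cyclodec-8-en-4-ol
Product: 20 (1S,2E,4R,8Z,10R)-10-[(tert-butyldimethylsilyl)oxy]-1-isopropyl-4,8-dimethylcyclodeca-2,8-dien-4-ol, via selenoxide 19 (not isolated)
Conditions: 30% H2O2, pyridine, CH2Cl2, 0 °C to rt
Reagents that add atoms: none
Why: Selenide oxidation and selenoxide syn-elimination, in which C4 carries no hydrogen so only a C2 hydrogen can be lost and the five-membered syn transition state in a ten-membered ring should favour the E alkene, giving the tertiary allylic alcohol without touching C4 (the C1 descriptor changes to S by priority only).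

Step 11
Reactants: 20 (1S,2E,4R,8Z,10R)-10-[(tert-butyldimethylsilyl)oxy]-1-isopropyl-4,8-dimethylcyclodeca-2,8-dien-4-ol
Product: 21 (1S,2E,4R,8Z,10R)-1-isopropyl-4,8-dimethylcyclodeca-2,8-diene-4,10-diol
Conditions: Bu4NF, THF, rt
Reagents that add atoms: none
Why: Fluoride-induced cleavage of the silyl ether, under which the tertiary allylic alcohol and both alkenes are stable.

Step 12
Reactants: 21 (1S,2E,4R,8Z,10R)-1-isopropyl-4,8-dimethylcyclodeca-2,8-diene-4,10-diol
Product: 22 (1S,2E,4R,8S,9R,10R)-8,9-epoxy-1-isopropyl-4,8-dimethylcyclodec-2-ene-4,10-diol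
Conditions: VO(acac)2 (5 mol%), t-BuOOH (1.1 equiv, in decane), CH2Cl2, 0 °C
Reagents that add atoms: tert-butyl hydroperoxide, CC(C)(C)OO
Why: Hydroxyl-directed vanadium-catalysed epoxidation, in which the metal-bound C10 alkoxide should deliver oxygen to the cis (α) face of the Z-C8=C9 alkene as with other medium-ring cycloalk-2-enols, setting C8 as S and C9 as R, while the more nucleophilic trisubstituted alkene beside the secondary carbinol should react ahead of the disubstituted alkene beside the tertiary C4 hydroxyl.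

Step 13
Reactants: 22 (1S,2E,4R,8S,9R,10R)-8,9-epoxy-1-isopropyl-4,8-dimethylcyclodec-2-ene-4,10-diol; 23 4-acetoxybenzoyl chloride
Product: 25 (1S,2E,4R,8S,9R,10R)-8,9-epoxy-4-hydroxy-1-isopropyl-4,8-dimethylcyclodec-2-en-10-yl 4-hydroxybenzoate, via 4-acetoxybenzoate 24 (not isolated)
Conditions: Et3N, DMAP (10 mol%), CH2Cl2, 0 °C to rt; then pyrrolidine, MeOH, rt
Reagents that add atoms: 4-acetoxybenzoyl chloride 23, CC(=O)Oc1ccc(cc1)C(Cl)=O
Why: Nucleophile-catalysed acylation of the secondary C10 hydroxyl (the tertiary C4 hydroxyl does not react, and the amine base protects the epoxide from HCl), then chemoselective aminolysis of the phenolic acetate, which is far more electrophilic than the hindered alkyl benzoate.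

Compound list
1 | 3-methylbutanal | CC(C)CC=O | starting material
2 | but-3-en-2-one (methyl vinyl ketone) | CC(=O)C=C | starting material
3 | (R)-2-isopropyl-5-oxohexanal (in situ) | CC(C)[C@H](C=O)CCC(C)=O | intermediate
4 | (R)-4-isopropylcyclohex-2-en-1-one | CC(C)[C@@H]1C=CC(=O)CC1 | intermediate
5 | (R)-2-iodo-4-isopropylcyclohex-2-en-1-one | CC(C)[C@@H]1C=C(I)C(=O)CC1 | intermediate
6 | isopropenylboronic acid pinacol ester | CC(=C)B1OC(C)(C)C(C)(C)O1 | starting material
7 | (R)-4-isopropyl-2-(prop-1-en-2-yl)cyclohex-2-en-1-one | CC(C)[C@@H]1C=C(C(C)=C)C(=O)CC1 | intermediate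
8 | (2R,3R,4S)-4-isopropyl-2-(prop-1-en-2-yl)-3-(4,4,5,5-tetramethyl-1,3,2-dioxaborolan-2-yl)cyclohexan-1-one, all-trans (in situ) | O=C1[C@@H](C(C)=C)[C@H](B2OC(C)(C)C(C)(C)O2)[C@@H](C(C)C)CC1 | intermediate
9 | (2S,3R,4R)-3-hydroxy-4-isopropyl-2-(prop-1-en-2-yl)cyclohexan-1-one | O=C1[C@@H](C(C)=C)[C@H](O)[C@@H](C(C)C)CC1 | intermediate
10 | (2S,3R,4R)-3-[(tert-butyldimethylsilyl)oxy]-4-isopropyl-2-(prop-1-en-2-yl)cyclohexan-1-one | O=C1[C@@H](C(C)=C)[C@H](O[Si](C)(C)C(C)(C)C)[C@@H](C(C)C)CC1 | intermediate
11 | (2S,3R,4R,6S)-3-[(tert-butyldimethylsilyl)oxy]-4-isopropyl-6-(phenylselanyl)-2-(prop-1-en-2-yl)cyclohexan-1-one | O=C1[C@@H](C(C)=C)[C@H](O[Si](C)(C)C(C)(C)C)[C@@H](C(C)C)C[C@@H]1[Se]c2ccccc2 | intermediate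
12 | vinylmagnesium bromide | C=C[Mg]Br | starting material
13 | (1R,2S,3R,4R,6S)-3-[(tert-butyldimethylsilyl)oxy]-1-ethenyl-4-isopropyl-6-(phenylselanyl)-2-(prop-1-en-2-yl)cyclohexan-1-ol | O[C@]1(C=C)[C@@H](C(C)=C)[C@H](O[Si](C)(C)C(C)(C)C)[C@@H](C(C)C)C[C@@H]1[Se]c2ccccc2 | intermediate
14 | potassium alkoxide of 13 (in situ) | [K+].[O-][C@]1(C=C)[C@@H](C(C)=C)[C@H](O[Si](C)(C)C(C)(C)C)[C@@H](C(C)C)C[C@@H]1[Se]c2ccccc2 | intermediate
15 | potassium C4=C5 enolate of 16 (in situ) | CC(C)[C@H]1C[C@H]([Se]c2ccccc2)/C([O-])=C/CC/C(C)=C\[C@@H]1O[Si](C)(C)C(C)(C)C.[K+] | intermediate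
16 | (1R,3S,8Z,10R)-10-[(tert-butyldimethylsilyl)oxy]-1-isopropyl-8-methyl-3-(phenylselanyl)cyclodec-8-en-4-one | CC(C)[C@H]1C[C@H]([Se]c2ccccc2)C(=O)CCC/C(C)=C\[C@@H]1O[Si](C)(C)C(C)(C)C | intermediate
17 | methylmagnesium bromide | C[Mg]Br | starting material
18 | (1R,3S,4R,8Z,10R)-10-[(tert-butyldimethylsilyl)oxy]-1-isopropyl-4,8-dimethyl-3-(phenylselanyl)cyclodec-8-en-4-ol | CC(C)[C@H]1C[C@H]([Se]c2ccccc2)[C@](C)(O)CCC/C(C)=C\[C@@H]1O[Si](C)(C)C(C)(C)C | intermediate
19 | selenoxide of 18, configuration at selenium open (in situ) | CC(C)[C@H]1C[C@H]([Se](=O)c2ccccc2)[C@](C)(O)CCC/C(C)=C\[C@@H]1O[Si](C)(C)C(C)(C)C | intermediate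
20 | (1S,2E,4R,8Z,10R)-10-[(tert-butyldimethylsilyl)oxy]-1-isopropyl-4,8-dimethylcyclodeca-2,8-dien-4-ol | CC(C)[C@H]1/C=C/[C@](C)(O)CCC/C(C)=C\[C@@H]1O[Si](C)(C)C(C)(C)C | intermediate
21 | (1S,2E,4R,8Z,10R)-1-isopropyl-4,8-dimethylcyclodeca-2,8-diene-4,10-diol | CC(C)[C@H]1/C=C/[C@](C)(O)CCC/C(C)=C\[C@@H]1O | intermediate
22 | (1S,2E,4R,8S,9R,10R)-8,9-epoxy-1-isopropyl-4,8-dimethylcyclodec-2-ene-4,10-diol | CC(C)[C@H]1/C=C/[C@](C)(O)CCC[C@]2(C)O[C@@H]2[C@@H]1O | intermediate
23 | 4-acetoxybenzoyl chloride | CC(=O)Oc1ccc(cc1)C(Cl)=O | starting material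
24 | 4-acetoxybenzoate of 22 at C10 (in situ) | CC(C)[C@H]1/C=C/[C@](C)(O)CCC[C@]2(C)O[C@@H]2[C@@H]1OC(=O)c1ccc(OC(C)=O)cc1 | intermediate
25 | (1S,2E,4R,8S,9R,10R)-8,9-epoxy-4-hydroxy-1-isopropyl-4,8-dimethylcyclodec-2-en-10-yl 4-hydroxybenzoate (CNP0278889.1) | CC(C)[C@H]1/C=C/[C@](C)(O)CCC[C@]2(C)O[C@@H]2[C@@H]1OC(=O)c1ccc(O)cc1 | target

Total step count: 13. Longest linear sequence: 13 steps (1 and 2 to 25).

Steps most likely to fail

1. Step 9. The risk is poor or reversed facial selectivity of the methyl addition, because the flexible α-seleno cyclodecenone may react through a chelated or non-Felkin conformer; enolisation of the acidic C3–H may also compete. The fallback sets out from 16 and removes selenium first: H2O2/pyridine would give, through the selenoxide F6, the (E)-enone F7. Titanium-catalysed asymmetric 1,2-methylation of this enone (Me2Zn, Ti(OiPr)4, chiral bis(sulfonamide) diol ligand of the enantiomeric series that delivers methyl to the β face) would then put the C4 centre under reagent control and rejoin the route at 20.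

2. Step 8. The risk is that the selenide does not survive the alkoxide conditions (attack at selenium, C–C fragmentation next to the oxido carbon, or loss of the C3 configuration through enolate equilibration), or that the [1,3] shift competes. The fallback keeps selenium out of the rearrangement and sets out from 10. Enolate dehydrogenation (LiN(iPr)2, then N-tert-butylbenzenesulfinimidoyl chloride, −78 °C) would give the cyclohexenone F1. Ethynylmagnesium bromide with CeCl3 (axial attack of the slim alkynyl nucleophile, cis to isopropenyl) would give the propargylic alcohol F2, and semi-hydrogenation (H2, Pd/CaCO3 poisoned with Pb(OAc)2, quinoline) the 1-vinylcyclohexenol F3. KH/18-crown-6 would then give the (2Z,8Z)-cyclodecadienone F4 by the same ring expansion. 1,4-Hydrosilylation (Et3SiH, RhCl(PPh3)3) would give the silyl enol ether F5 with the enol double bond on the C3 side, and PhSeCl would return the sequence to 16.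

3. Step 12. The risk is competing epoxidation of the C2=C3 alkene directed by the tertiary C4 hydroxyl, or insufficient facial selectivity at C8=C9. The fallback sets out from 21 and replaces substrate direction by reagent control: Katsuki–Sharpless epoxidation (Ti(OiPr)4, D-(−)-diethyl tartrate, t-BuOOH, 4 Å sieves, CH2Cl2, −20 °C). The (10R) secondary carbinol is the matched enantiomer for this tartrate and should give the erythro epoxy alcohol, while tertiary allylic alcohols are not substrates; the sequence returns at 22 and no new compound is made (F0).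

Further compounds
F1 | step 8 | (4S,5R,6S)-5-[(tert-butyldimethylsilyl)oxy]-4-isopropyl-6-(prop-1-en-2-yl)cyclohex-2-en-1-one | O=C1[C@@H](C(C)=C)[C@H](O[Si](C)(C)C(C)(C)C)[C@@H](C(C)C)C=C1
F2 | step 8 | (1S,4S,5R,6S)-5-[(tert-butyldimethylsilyl)oxy]-1-ethynyl-4-isopropyl-6-(prop-1-en-2-yl)cyclohex-2-en-1-ol | O[C@]1(C#C)[C@@H](C(C)=C)[C@H](O[Si](C)(C)C(C)(C)C)[C@@H](C(C)C)C=C1
F3 | step 8 | (1S,4S,5R,6S)-5-[(tert-butyldimethylsilyl)oxy]-1-ethenyl-4-isopropyl-6-(prop-1-en-2-yl)cyclohex-2-en-1-ol | O[C@]1(C=C)[C@@H](C(C)=C)[C@H](O[Si](C)(C)C(C)(C)C)[C@@H](C(C)C)C=C1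
F4 | step 8 | (1S,2Z,8Z,10R)-10-[(tert-butyldimethylsilyl)oxy]-1-isopropyl-8-methylcyclodeca-2,8-dien-4-one | CC(C)[C@H]1/C=C\C(=O)CCC/C(C)=C\[C@@H]1O[Si](C)(C)C(C)(C)C
F5 | step 8 | (1R,8Z,10R)-10-[(tert-butyldimethylsilyl)oxy]-1-isopropyl-8-methyl-4-[(triethylsilyl)oxy]cyclodeca-3,8-diene, C3=C4 geometry open | CC(C)[C@H]1CC=C(O[Si](CC)(CC)CC)CCC/C(C)=C\[C@@H]1O[Si](C)(C)C(C)(C)C
F6 | step 9 | selenoxide of 16, configuration at selenium open | CC(C)[C@H]1C[C@H]([Se](=O)c2ccccc2)C(=O)CCC/C(C)=C\[C@@H]1O[Si](C)(C)C(C)(C)C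
F7 | step 9 | (1S,2E,8Z,10R)-10-[(tert-butyldimethylsilyl)oxy]-1-isopropyl-8-methylcyclodeca-2,8-dien-4-one | CC(C)[C@H]1/C=C/C(=O)CCC/C(C)=C\[C@@H]1O[Si](C)(C)C(C)(C)C
F0 | step 12 | none | none
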